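(The numbers in the tables were computed for substances that don't exist, and the scatter is random.)

The G charged stands as G, as D or in J, so I kept the account by the fraction g of G left, not by the D made.

| flask | G | L | remark | time |
|---|---|---|---|---|
| red | 1.5 M | 1.5 M | run made earlier |  |
| grey | 1.5 M | 1.9 M | run made earlier |  |
| amber | 1.5 M | 2.3 M | run made earlier |  |
| blue | 0.81 M | 1.35 M | run made earlier |  |
| south-west | 0.80 M | 1.35 M |  | 12 h |
| north | 1.5 M | 1.35 M |  | 12 h |
| south | 3.0 M | 2.00 M |  | 12 h |
| south-east | 0.40 M | 2.50 M |  | 12 h |

| red: time / h | red: D / % | grey: time / h | grey: D / % | amber: time / h | amber: D / % | blue: time / h | blue: D / % |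
|---|---|---|---|---|---|---|---|
| 0.833 | 7.2 | 0.833 | 10.0 | 0.833 | 11.1 | 0.667 | 5.9 |
| 2.00 | 14.6 | 2.00 | 17.3 | 2.00 | 22.8 | 1.33 | 10.4 |
| 4.00 | 23.1 | 4.00 | 28.8 | 4.00 | 33.7 | 2.50 | 18.1 |
| 6.00 | 27.0 | 6.00 | 35.2 | 6.00 | 41.0 | 4.00 | 23.1 |
| 8.00 | 32.9 | 8.00 | 41.4 | 8.00 | 45.9 | 8.00 | 35.5 |

(each reading ± 1 percentage point)

- the flasks put in order of amount of D, in percent of the G charged, best first, at 12 h (south-west / north / south / south-east)
- the amount of D, in percent of the G charged of the flask you put first, at 12 h
- the amount of D, in percent of the G charged of the flask you put last, at 12 h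

- percentages count the G that a species holds: one J counts as two
- what was read earlier has a scatter of 1 percentage point, one standard deviation
- candidate steps: 2 G -> J; G + L <-> D + X

If D forms at k[G][L], the first readings of red, grey, amber and blue, each divided by its time and its L, give k = 0.0611 M⁻¹ h⁻¹. Between its last two readings, blue gained 0.0310 h⁻¹ of its charge, around D = 29.3% and L = 1.11 M. So g was near 45.6%, and the balance puts 25.1% in J.

D's rate goes with [G][L] and J's with [G]², so I carried the split constant w, the G going to D per G going to J at one L per G charged: 0.701. A flask's split (selectivity factor) is then s = w·L/G, with G as charged. With s held, 1/g = (1 + 1/s)·exp(kLt) − 1/s and D = s·ln((s + 1)/(s + g)).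

For south-west, s = 1.18, and L held at its charge gives 50.4%. The second way runs blue's last slope on to 12 h. G and L were both falling, so this is a ceiling: 47.9%. The ledger stood above it, so the ledger cheated by holding L. Taking off half of the L spent leaves 1.15 M and gives 45.1%, below the ceiling.

South, at s = 0.467, falls from 45.5% to 33.9% the same way. South-east, with L taken at 2.30 M and s = 4.03, gives 74.2%. North, at s = 0.631, falls from 43.6% to 35.5% the same way, so my reckoning puts it less than south-west and more than south.

The forecast gave south-east > south-west > north > south, top 71%, low 33%, a little apart from my two numbers, and added: “North versus south is nearly a tie.”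

    2 G → J (k = 0.0520 M⁻¹ h⁻¹)
    G + L ⇌ D + X (K = 3.00, k = 0.0650 M⁻¹ h⁻¹)

The flasks gave south-east > south-west > north > south, with 73.4% and 31.3%. South-east had not come to rest: at 120 h, ten times the time asked, it held 83.2% D. Fed the G left in south-east, 15.2% at 12.0 h and 4.22% at 120 h, the ledger gives 74.4% and 85.1%. The neighbour of south charged with 1.2 M of G kept 18% G, and w gives it 52.4% D against a simulated 49.5%. South moved the other way: its D fell from 31.3% to 25.2% at 120 h, while J rose to 70.3%.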